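The synthesis rests on cutting the orsellinate away at two bonds: the ester C–O bond on the hindered secondary C6 carbinol of ring A (adjacent to quaternary C7) and the aryl C–C bond that corresponds to C2–C7 of a 3,5,7-trioxooctanoyl chain. In a single operation a diketo-dioxinone is thermolysed to an acylketene that acylates the C6 hydroxyl, and the resulting triketo ester cyclises and aromatises to the resorcylate. The precursor is the unprotected (6R,7R)-diol of the 3-oxiranyl-5,6,7,8-tetrahydro-1H-isochromen-8-one, built from (R)-carvone (ring A and C1) and an epoxy-alkyne from (E)-crotyl alcohol (C3, C4, oxirane), joined by Sonogashira coupling and 6-endo oxa-Michael closure of ring B.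

Key step: step 16

Remark: ring positions of all intermediates carry the isochromene numbering of the target (C1, O2, C3, C4, C4a, C5–C8, C8a), and the tertiary, ketone-flanked C7 hydroxyl is assumed to be much slower toward the acylketene than the secondary C6 hydroxyl, so diol 22 is used unprotected.

Step 1
Reactants: 1 (E)-but-2-en-1-ol
Product: 2 [(2R,3R)-3-methyloxiran-2-yl]methanol
Conditions: Ti(OiPr)4 (cat.), D-(−)-diisopropyl tartrate (cat.), tBuOOH, 4 Å MS, CH2Cl2, −20 °C
Reagents that add atoms: tert-butyl hydroperoxide, CC(C)(C)OO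
Why: Katsuki–Sharpless asymmetric epoxidation of an (E)-allylic alcohol is stereospecific (trans oxirane), and the D-tartrate ligand sets both new centres as (2R,3R).

Step 2
Reactants: 2 [(2R,3R)-3-methyloxiran-2-yl]methanol
Product: 4 (2R,3R)-2-ethynyl-3-methyloxirane, via epoxy aldehyde 3 (not isolated)
Conditions: TEMPO (cat.), PhI(OAc)2, CH2Cl2, rt; then MeOH, K2CO3, dimethyl (1-diazo-2-oxopropyl)phosphonate, 0 °C → rt; 4 kept as a THF solution
Reagents that add atoms: dimethyl (1-diazo-2-oxopropyl)phosphonate, COP(=O)(OC)C(=[N+]=[N-])C(C)=O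
Why: Oxoammonium oxidation followed by Seyferth–Gilbert homologation under the Ohira–Bestmann protocol adds one carbon without touching either oxirane centre, and telescoping avoids isolating the volatile aldehyde.

Step 3
Reactants: 5 2,2,6-trimethyl-4H-1,3-dioxin-4-one
Product: 6 2,2-dimethyl-6-(2-oxopropyl)-4H-1,3-dioxin-4-one
Conditions: 5 (2 equiv), LiN(SiMe3)2 (2 equiv), THF, −78 °C; AcCl (1 equiv); 1 M HCl
Reagents that add atoms: acetyl chloride, CC(Cl)=O
Why: γ-Deprotonation gives the vinylogous lithium enolate, which undergoes Claisen-type C-acylation at the exocyclic carbon; the second equivalent of enolate is consumed by the more acidic product.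

Step 4
Reactants: 6 2,2-dimethyl-6-(2-oxopropyl)-4H-1,3-dioxin-4-one
Product: 7 2,2-dimethyl-6-(2,4-dioxopentyl)-4H-1,3-dioxin-4-one
Conditions: LiN(iPr)2 (2.2 equiv), THF, −78 °C; MeC(O)N(OMe)Me; 1 M HCl, −78 → 0 °C
Reagents that add atoms: N-methoxy-N-methylacetamide, CON(C)C(C)=O
Why: The dianion of the keto-dioxinone reacts at its less stabilised terminal carbon, and acylation with a Weinreb amide stops at the chelated tetrahedral adduct, so a single acetyl group is added.

Step 5
Reactants: 8 (R)-carvone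
Product: 9 (5R,6R)-6-(hydroxymethyl)-2-methyl-5-(prop-1-en-2-yl)cyclohex-2-en-1-one
Conditions: LiN(iPr)2, THF, −78 °C; CH2O (gas, cracked paraformaldehyde); AcOH quench
Reagents that add atoms: formaldehyde, C=O
Why: Aldol addition of the kinetic α′-lithium enolate to monomeric formaldehyde installs C1 anti to the isopropenyl group (trans, 6R); this centre is only a relay and is erased in step 12.

Step 6
Reactants: 9 (5R,6R)-6-(hydroxymethyl)-2-methyl-5-(prop-1-en-2-yl)cyclohex-2-en-1-one
Product: 10 (5R,6R)-6-{[(tert-butyldiphenylsilyl)oxy]methyl}-2-methyl-5-(prop-1-en-2-yl)cyclohex-2-en-1-one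
Conditions: tBuPh2SiCl, imidazole, DMF, 0 °C → rt
Reagents that add atoms: tert-butyldiphenylsilyl chloride, CC(C)(C)[Si](Cl)(c1ccccc1)c1ccccc1
Why: Standard silylation of the primary aldol hydroxyl; this silyl group is chosen because it should survive the acid of step 13 and mask the C1 oxygen during the coupling of step 14.

Step 7
Reactants: 10 (5R,6R)-6-{[(tert-butyldiphenylsilyl)oxy]methyl}-2-methyl-5-(prop-1-en-2-yl)cyclohex-2-en-1-one
Product: 12 (1R,6S)-6-{[(tert-butyldiphenylsilyl)oxy]methyl}-4-methyl-5-oxocyclohex-3-en-1-yl acetate, via methoxy hydroperoxide 11 (not isolated)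
Conditions: O3, CH2Cl2/MeOH, −78 °C; then Ac2O, Et3N, DMAP (cat.), −78 °C → rt
Reagents that add atoms: ozone, [O-][O+]=O; methanol, CO
Why: Ozone selects the electron-rich 1,1-disubstituted alkene over the enone, methanol traps the carbonyl oxide as 11, and acetylation triggers the Criegee rearrangement in which the ring carbon migrates to oxygen with retention, so C4a receives its oxygen (the acetyl carbons of 12 are the former isopropenyl C2 and methyl).

Step 8
Reactants: 12 (1R,6S)-6-{[(tert-butyldiphenylsilyl)oxy]methyl}-4-methyl-5-oxocyclohex-3-en-1-yl acetate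
Product: 14 (1R,2S,3R)-2-{[(tert-butyldiphenylsilyl)oxy]methyl}-4-methylcyclohex-4-ene-1,3-diol, via allylic alcohol acetate 13 (not isolated)
Conditions: NaBH4, CeCl3·7H2O, MeOH, −78 °C; then K2CO3, rt
Reagents that add atoms: none
Why: Luche reduction delivers hydride 1,2 and axially, placing the new C8 hydroxyl equatorial and cis to the C4a oxygen (new stereocentre, minor epimer removable), and methanolysis of the acetate in the same pot gives the diol.

Step 9
Reactants: 14 (1R,2S,3R)-2-{[(tert-butyldiphenylsilyl)oxy]methyl}-4-methylcyclohex-4-ene-1,3-diol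
Product: 15 (1R,2R,3R,4S,5R)-4-{[(tert-butyldiphenylsilyl)oxy]methyl}-2-methylcyclohexane-1,2,3,5-tetrol
Conditions: OsO4 (cat.), N-methylmorpholine N-oxide, acetone/H2O, rt
Reagents that add atoms: N-methylmorpholine N-oxide, C[N+]1([O-])CCOCC1; water, O
Why: Upjohn dihydroxylation adds both oxygens syn (cis-diol) to the face of C6=C7 opposite the allylic C8 hydroxyl and the C4a hydroxyl (Kishi anti rule), which fixes C6 and C7 as R,R; the syn-face diastereomer is separable at this stage or as 16.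

Step 10
Reactants: 15 (1R,2R,3R,4S,5R)-4-{[(tert-butyldiphenylsilyl)oxy]methyl}-2-methylcyclohexane-1,2,3,5-tetrol
Product: 16 (3aS,4R,5S,6R,7aR)-5-{[(tert-butyldiphenylsilyl)oxy]methyl}-2,2,3a-trimethylhexahydro-2H-1,3-benzodioxole-4,6-diol
Conditions: Me2C(OMe)2 (1.5 equiv), PPTS (cat.), acetone, rt
Reagents that add atoms: 2,2-dimethoxypropane, COC(C)(C)OC
Why: Under thermodynamic ketalisation only the cis-vicinal C6/C7 diol can close a dioxolane (C7/C8 are trans and the C8/C4a pair would need a triaxial chair), so the two secondary hydroxyls destined for oxidation stay free.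

Step 11
Reactants: 16 (3aS,4R,5S,6R,7aR)-5-{[(tert-butyldiphenylsilyl)oxy]methyl}-2,2,3a-trimethylhexahydro-2H-1,3-benzodioxole-4,6-diol
Product: 17 (3aR,7aR)-5-{[(tert-butyldiphenylsilyl)oxy]methyl}-2,2,3a-trimethyltetrahydro-1,3-benzodioxole-4,6-dione (C5 epimers and enol tautomers)
Conditions: IBX (3 equiv), EtOAc, 75 °C
Reagents that add atoms: none
Why: IBX in hot ethyl acetate oxidises both secondary alcohols and is a standard reagent for taking β-hydroxy ketones to β-diketones without over-oxidation; C6 and C7 are protected and unaffected.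

Step 12
Reactants: 17 (3aR,7aR)-5-{[(tert-butyldiphenylsilyl)oxy]methyl}-2,2,3a-trimethyltetrahydro-1,3-benzodioxole-4,6-dione
Product: 18 (3aR,7aR)-5-{[(tert-butyldiphenylsilyl)oxy]methyl}-2,2,3a-trimethyl-4-oxo-3a,4,7,7a-tetrahydro-1,3-benzodioxol-6-yl trifluoromethanesulfonate
Conditions: Tf2O, 2,6-lutidine, CH2Cl2, −78 °C
Reagents that add atoms: trifluoromethanesulfonic anhydride, O=S(=O)(OS(=O)(=O)C(F)(F)F)C(F)(F)F
Why: O-Sulfonylation of the vinylogous acid should occur at the enol oxygen on C4a, which is remote from the quaternary, α-oxygenated C7 and so less hindered and more electron-rich than the C8 oxygen; cold hindered base should prevent loss of the silyloxymethyl group from the enolate.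

Step 13
Reactants: 18 (3aR,7aR)-5-{[(tert-butyldiphenylsilyl)oxy]methyl}-2,2,3a-trimethyl-4-oxo-3a,4,7,7a-tetrahydro-1,3-benzodioxol-6-yl trifluoromethanesulfonate
Product: 19 (4R,5R)-2-{[(tert-butyldiphenylsilyl)oxy]methyl}-4,5-dihydroxy-4-methyl-3-oxocyclohex-1-en-1-yl trifluoromethanesulfonate
Conditions: TFA/H2O/CH2Cl2, 0 °C
Reagents that add atoms: none
Why: Aqueous acid hydrolyses the dioxolane of the cis-diol, while the primary tert-butyldiphenylsilyl ether and the vinylogous acyl triflate tolerate brief cold acid; the acid-labile oxirane is not yet present.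

Step 14
Reactants: 19 (4R,5R)-2-{[(tert-butyldiphenylsilyl)oxy]methyl}-4,5-dihydroxy-4-methyl-3-oxocyclohex-1-en-1-yl trifluoromethanesulfonate, 4 (2R,3R)-2-ethynyl-3-methyloxirane
Product: 20 (5R,6R)-2-{[(tert-butyldiphenylsilyl)oxy]methyl}-5,6-dihydroxy-6-methyl-3-{[(2R,3R)-3-methyloxiran-2-yl]ethynyl}cyclohex-2-en-1-one
Conditions: PdCl2(PPh3)2 (cat.), CuI (cat.), Et3N, THF, 0 °C → rt
Reagents that add atoms: none
Why: Sonogashira coupling of an electron-poor β-triflyloxy enone runs at or below room temperature, where the terminal alkynyl oxirane and the free diol are tolerated, and the silyl ether keeps the C1 oxygen from cyclising under palladium or copper.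

Step 15
Reactants: 20 (5R,6R)-2-{[(tert-butyldiphenylsilyl)oxy]methyl}-5,6-dihydroxy-6-methyl-3-{[(2R,3R)-3-methyloxiran-2-yl]ethynyl}cyclohex-2-en-1-one
Product: 22 (6R,7R)-6,7-dihydroxy-7-methyl-3-[(2S,3R)-3-methyloxiran-2-yl]-5,6,7,8-tetrahydro-1H-isochromen-8-one, via free enynol 21 (not isolated)
Conditions: Bu4NF, THF, 0 °C → rt
Reagents that add atoms: none
Why: Fluoride unmasks the C1 alkoxide, which adds to C3, the δ-carbon of the ynenone, in a polarity-matched 6-endo-dig oxa-Michael (1,6-conjugate) addition; protonation at C4 gives the dienol ether of ring B, and no stereocentre is formed.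

Step 16
Reactants: 22 (6R,7R)-6,7-dihydroxy-7-methyl-3-[(2S,3R)-3-methyloxiran-2-yl]-5,6,7,8-tetrahydro-1H-isochromen-8-one, 7 2,2-dimethyl-6-(2,4-dioxopentyl)-4H-1,3-dioxin-4-one
Product: 26 (6R,7R)-7-hydroxy-7-methyl-3-[(2S,3R)-3-methyloxiran-2-yl]-8-oxo-5,6,7,8-tetrahydro-1H-isochromen-6-yl 2,4-dihydroxy-6-methylbenzoate, via acylketene 23 (not isolated), via triketo ester 24 (not isolated), via aldol carbinol 25 (not isolated)
Conditions: 7 (1.2 equiv), PhMe, 110 °C, 4 Å MS; cool, Et3N (cat.), CH2Cl2, rt; then AcOH/NaOAc buffer (pH 5), rt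
Reagents that add atoms: none
Why: Retro-[4+2] of 7 expels acetone and releases acylketene 23, which the C6 hydroxyl of 22 should add to through a six-membered hydrogen-bonded transition state, forming the ester C–O bond of 24 without any coupling agent. Mild base then enolises C2 of the 3,5,7-triketo ester, C2 attacks the C7 carbonyl in a 6-(enolendo)-exo-trig aldol closure to 25, and buffered acid removes water so that the ring aromatises to the 2,4-dihydroxy-6-methylbenzoate with hydroxyls and methyl placed automatically. The closest known reaction type is dioxinone thermolysis with acylketene capture by alcohols followed by triketo-ester aldol aromatisation to resorcylates. No stereocentre is created, and C6 and C7 are carried through unchanged because the C6–O bond is never broken. Site selectivity for C6 over C7 rests on the tertiary, ketone-flanked C7 hydroxyl being far slower toward the ketene, supported by near-stoichiometric 7. Catalytic amine at room temperature should favour the C2-to-C7 aldol over pyranone or Claisen closures that would expel the alcohol, and should be too mild to cause vinylogous loss of the C6 acyloxy group or opening of the oxirane.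

Compound list
1 | (E)-but-2-en-1-ol | C/C=C/CO | starting material
2 | [(2R,3R)-3-methyloxiran-2-yl]methanol | OC[C@H]1O[C@@H]1C | intermediate
3 | (2S,3R)-3-methyloxirane-2-carbaldehyde | O=C[C@H]1O[C@@H]1C | intermediate (not isolated)
4 | (2R,3R)-2-ethynyl-3-methyloxirane | C#C[C@H]1O[C@@H]1C | intermediate
5 | 2,2,6-trimethyl-4H-1,3-dioxin-4-one | CC1=CC(=O)OC(C)(C)O1 | starting material
6 | 2,2-dimethyl-6-(2-oxopropyl)-4H-1,3-dioxin-4-one | CC(=O)CC1=CC(=O)OC(C)(C)O1 | intermediate
7 | 2,2-dimethyl-6-(2,4-dioxopentyl)-4H-1,3-dioxin-4-one | CC(=O)CC(=O)CC1=CC(=O)OC(C)(C)O1 | intermediate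
8 | (R)-carvone | CC1=CC[C@H](CC1=O)C(C)=C | starting material
9 | (5R,6R)-6-(hydroxymethyl)-2-methyl-5-(prop-1-en-2-yl)cyclohex-2-en-1-one | CC1=CC[C@@H](C(C)=C)[C@H](CO)C1=O | intermediate
10 | (5R,6R)-6-{[(tert-butyldiphenylsilyl)oxy]methyl}-2-methyl-5-(prop-1-en-2-yl)cyclohex-2-en-1-one | CC1=CC[C@@H](C(C)=C)[C@H](CO[Si](c2ccccc2)(c2ccccc2)C(C)(C)C)C1=O | intermediate
11 | (5R,6R)-6-{[(tert-butyldiphenylsilyl)oxy]methyl}-5-(1-hydroperoxy-1-methoxyethyl)-2-methylcyclohex-2-en-1-one | CC1=CC[C@@H](C(C)(OC)OO)[C@H](CO[Si](c2ccccc2)(c2ccccc2)C(C)(C)C)C1=O | intermediate (not isolated)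
12 | (1R,6S)-6-{[(tert-butyldiphenylsilyl)oxy]methyl}-4-methyl-5-oxocyclohex-3-en-1-yl acetate | CC1=CC[C@@H](OC(C)=O)[C@H](CO[Si](c2ccccc2)(c2ccccc2)C(C)(C)C)C1=O | intermediate
13 | (1R,5R,6R)-6-{[(tert-butyldiphenylsilyl)oxy]methyl}-5-hydroxy-4-methylcyclohex-3-en-1-yl acetate | CC1=CC[C@@H](OC(C)=O)[C@H](CO[Si](c2ccccc2)(c2ccccc2)C(C)(C)C)[C@H]1O | intermediate (not isolated)
14 | (1R,2S,3R)-2-{[(tert-butyldiphenylsilyl)oxy]methyl}-4-methylcyclohex-4-ene-1,3-diol | CC1=CC[C@@H](O)[C@H](CO[Si](c2ccccc2)(c2ccccc2)C(C)(C)C)[C@H]1O | intermediate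
15 | (1R,2R,3R,4S,5R)-4-{[(tert-butyldiphenylsilyl)oxy]methyl}-2-methylcyclohexane-1,2,3,5-tetrol | C[C@@]1(O)[C@H](O)C[C@@H](O)[C@H](CO[Si](c2ccccc2)(c2ccccc2)C(C)(C)C)[C@H]1O | intermediate
16 | (3aS,4R,5S,6R,7aR)-5-{[(tert-butyldiphenylsilyl)oxy]methyl}-2,2,3a-trimethylhexahydro-2H-1,3-benzodioxole-4,6-diol | C[C@@]12OC(C)(C)O[C@@H]1C[C@@H](O)[C@H](CO[Si](c3ccccc3)(c3ccccc3)C(C)(C)C)[C@H]2O | intermediate
17 | (3aR,7aR)-5-{[(tert-butyldiphenylsilyl)oxy]methyl}-2,2,3a-trimethyltetrahydro-1,3-benzodioxole-4,6-dione | C[C@@]12OC(C)(C)O[C@@H]1CC(=O)C(CO[Si](c3ccccc3)(c3ccccc3)C(C)(C)C)C2=O | intermediate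
18 | (3aR,7aR)-5-{[(tert-butyldiphenylsilyl)oxy]methyl}-2,2,3a-trimethyl-4-oxo-3a,4,7,7a-tetrahydro-1,3-benzodioxol-6-yl trifluoromethanesulfonate | C[C@@]12OC(C)(C)O[C@@H]1CC(OS(=O)(=O)C(F)(F)F)=C(CO[Si](c3ccccc3)(c3ccccc3)C(C)(C)C)C2=O | intermediate
19 | (4R,5R)-2-{[(tert-butyldiphenylsilyl)oxy]methyl}-4,5-dihydroxy-4-methyl-3-oxocyclohex-1-en-1-yl trifluoromethanesulfonate | C[C@@]1(O)[C@H](O)CC(OS(=O)(=O)C(F)(F)F)=C(CO[Si](c2ccccc2)(c2ccccc2)C(C)(C)C)C1=O | intermediate
20 | (5R,6R)-2-{[(tert-butyldiphenylsilyl)oxy]methyl}-5,6-dihydroxy-6-methyl-3-{[(2R,3R)-3-methyloxiran-2-yl]ethynyl}cyclohex-2-en-1-one | C[C@@]1(O)[C@H](O)CC(C#C[C@H]2O[C@@H]2C)=C(CO[Si](c3ccccc3)(c3ccccc3)C(C)(C)C)C1=O | intermediate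
21 | (5R,6R)-5,6-dihydroxy-2-(hydroxymethyl)-6-methyl-3-{[(2R,3R)-3-methyloxiran-2-yl]ethynyl}cyclohex-2-en-1-one | C[C@@]1(O)[C@H](O)CC(C#C[C@H]2O[C@@H]2C)=C(CO)C1=O | intermediate (not isolated)
22 | (6R,7R)-6,7-dihydroxy-7-methyl-3-[(2S,3R)-3-methyloxiran-2-yl]-5,6,7,8-tetrahydro-1H-isochromen-8-one | O[C@@H]1CC2=C(COC([C@H]3O[C@@H]3C)=C2)C(=O)[C@]1(C)O | intermediate
23 | 3,5,7-trioxooct-1-en-1-one (acylketene) | CC(=O)CC(=O)CC(=O)C=C=O | intermediate (not isolated)
24 | (6R,7R)-7-hydroxy-7-methyl-3-[(2S,3R)-3-methyloxiran-2-yl]-8-oxo-5,6,7,8-tetrahydro-1H-isochromen-6-yl 3,5,7-trioxooctanoate | CC(=O)CC(=O)CC(=O)CC(=O)O[C@@H]1CC2=C(COC([C@H]3O[C@@H]3C)=C2)C(=O)[C@]1(C)O | intermediate (not isolated)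
25 | (6R,7R)-7-hydroxy-7-methyl-3-[(2S,3R)-3-methyloxiran-2-yl]-8-oxo-5,6,7,8-tetrahydro-1H-isochromen-6-yl 2-hydroxy-2-methyl-4,6-dioxocyclohexane-1-carboxylate | CC1(O)CC(=O)CC(=O)C1C(=O)O[C@@H]2CC3=C(COC([C@H]4O[C@@H]4C)=C3)C(=O)[C@]2(C)O | intermediate (not isolated)
26 | (6R,7R)-7-hydroxy-7-methyl-3-[(2S,3R)-3-methyloxiran-2-yl]-8-oxo-5,6,7,8-tetrahydro-1H-isochromen-6-yl 2,4-dihydroxy-6-methylbenzoate | Cc1cc(O)cc(O)c1C(=O)O[C@@H]1CC2=C(COC([C@H]3O[C@@H]3C)=C2)C(=O)[C@]1(C)O | target

Total step count: 16. Longest linear sequence: 12 steps (8 to 26, steps 5–16).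

Steps most likely to fail

Step 16. The ketene may be captured by the tertiary C7 hydroxyl or close on itself to a pyranone before the C6 hydroxyl reacts, and the base used for aromatisation may trigger vinylogous loss of the new C6 acyloxy group. The fallback sets out from 22 and returns at 26 by classical acylation. Commercial orsellinic acid would be persilylated (tBuMe2SiCl, imidazole, DMF) to tert-butyldimethylsilyl 2,4-bis[(tert-butyldimethylsilyl)oxy]-6-methylbenzoate F1. Oxalyl chloride with catalytic DMF would convert the silyl ester directly into 2,4-bis[(tert-butyldimethylsilyl)oxy]-6-methylbenzoyl chloride F2. Acylation of the C6 hydroxyl of 22 (Et3N, DMAP, CH2Cl2) should give the bis-silyl ester of 26 F3, and Bu4NF buffered with AcOH would free both phenols to give 26.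

Step 9. Facial discrimination in the osmylation may be insufficient; attack syn to the C8 hydroxyl gives the diastereomer that becomes the enantiomeric series once C8, C8a and C4a are flattened. The fallback sets out from 14 and returns at 16, with a bulky allylic silyl ether as the control element. Both secondary hydroxyls would be silylated (Et3SiOTf, 2,6-lutidine) to the 1,3-bis(triethylsilyl) ether of 14 F4. Osmylation (OsO4 cat., N-methylmorpholine N-oxide) anti to the allylic silyl ether should give the cis-diol bis(triethylsilyl) ether F5, and ketalisation (Me2C(OMe)2, PPTS) its acetonide F6. HF·pyridine/pyridine in THF at 0 °C would remove the two secondary triethylsilyl ethers, leave the primary tert-butyldiphenylsilyl ether, and give 16.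

Step 7. Acetic acid may be eliminated from the newly formed β-acetoxy ketone under the amine base of the Criegee sequence, followed by tautomerisation to a phenol. The fallback sets out from 10 and returns at 12 without amine base. Ozonolysis with reductive work-up (O3, CH2Cl2, −78 °C; Me2S) would give (5R,6R)-5-acetyl-6-{[(tert-butyldiphenylsilyl)oxy]methyl}-2-methylcyclohex-2-en-1-one F7. Baeyer–Villiger oxidation (mCPBA, NaHCO3, CH2Cl2) should then migrate the secondary ring carbon with retention and give 12.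

Further compounds
F1 | step 16 | tert-butyldimethylsilyl 2,4-bis[(tert-butyldimethylsilyl)oxy]-6-methylbenzoate | Cc1cc(O[Si](C)(C)C(C)(C)C)cc(O[Si](C)(C)C(C)(C)C)c1C(=O)O[Si](C)(C)C(C)(C)C
F2 | step 16 | 2,4-bis[(tert-butyldimethylsilyl)oxy]-6-methylbenzoyl chloride | Cc1cc(O[Si](C)(C)C(C)(C)C)cc(O[Si](C)(C)C(C)(C)C)c1C(Cl)=O
F3 | step 16 | (6R,7R)-7-hydroxy-7-methyl-3-[(2S,3R)-3-methyloxiran-2-yl]-8-oxo-5,6,7,8-tetrahydro-1H-isochromen-6-yl 2,4-bis[(tert-butyldimethylsilyl)oxy]-6-methylbenzoate | Cc1cc(O[Si](C)(C)C(C)(C)C)cc(O[Si](C)(C)C(C)(C)C)c1C(=O)O[C@@H]1CC2=C(COC([C@H]3O[C@@H]3C)=C2)C(=O)[C@]1(C)O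
F4 | step 9 | 1,3-bis(triethylsilyl) ether of 14 (stereocentres as in 14) | CC1=CC[C@@H](O[Si](CC)(CC)CC)[C@H](CO[Si](c2ccccc2)(c2ccccc2)C(C)(C)C)[C@H]1O[Si](CC)(CC)CC
F5 | step 9 | 3,5-bis(triethylsilyl) ether of tetrol 15 (free cis-1,2-diol, stereocentres as in 15) | C[C@@]1(O)[C@H](O)C[C@@H](O[Si](CC)(CC)CC)[C@H](CO[Si](c2ccccc2)(c2ccccc2)C(C)(C)C)[C@H]1O[Si](CC)(CC)CC
F6 | step 9 | 4,6-bis(triethylsilyl) ether of acetonide 16 (stereocentres as in 16) | C[C@@]12OC(C)(C)O[C@@H]1C[C@@H](O[Si](CC)(CC)CC)[C@H](CO[Si](c3ccccc3)(c3ccccc3)C(C)(C)C)[C@H]2O[Si](CC)(CC)CC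
F7 | step 7 | (5R,6R)-5-acetyl-6-{[(tert-butyldiphenylsilyl)oxy]methyl}-2-methylcyclohex-2-en-1-one | CC1=CC[C@@H](C(C)=O)[C@H](CO[Si](c2ccccc2)(c2ccccc2)C(C)(C)C)C1=O
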